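**Retrosynthetic overview**
- C13–Br (last) and C9–Br come from SN2 inversions of the (13S)-allylic and (9S)-ring alcohols.
- C10–C11 is made by a nickel-catalysed Negishi coupling of a C1–C10 furanosyl bromide with a (Z)-C11–C15 alkenylzinc; this sets C10 trans to both the C9 oxygen and the C7 side chain.
- The only ring (oxolane, O/C7–C10) is closed before the coupling by transacetalisation of the C7 hydroxyl onto a C10 dimethyl acetal; C9 comes from a 1,3-anti reduction.
- C7–C8 is made by a Cornforth-anti lithium aldol of an (R)-α-chloroaldehyde (C1–C7, already carrying C6–Cl and the Z-enyne) with 1,1-dimethoxyacetone.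
- The Z-enyne comes from cis-1,2-dichloroethene by Sonogashira then Negishi coupling; the C11–C15 iodide from an acyl Sonogashira, Noyori reduction (C13) and diimide reduction of an iodoalkyne.

Assumption: positions are given in the C15 chain numbering, C1 (alkyne CH) to C15 (ethyl CH3); the SMILES is read as the (3Z,6R,7S,9R,10R,11Z,13R) isomer with a 2,5-trans oxolane and Br at C9 cis to the C10 alkenyl group.

**Route**

Step 1
Reactants: 1 cis-1,2-dichloroethene (fivefold excess); 2 ethynyltrimethylsilane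
Product: 3 (Z)-(4-chlorobut-3-en-1-yn-1-yl)trimethylsilane
Conditions: Pd(PPh3)4 (5 mol%), CuI (10 mol%), n-BuNH2, Et2O, 23 °C
Reagents that add atoms: none
Why: Sonogashira mono-coupling of the cis-dihalide proceeds with retention, so the C3=C4 Z geometry is fixed here.

Step 2
Reactants: 3 (Z)-(4-chlorobut-3-en-1-yn-1-yl)trimethylsilane; 4 ethyl 3-iodopropanoate
Product: 6 ethyl (Z)-7-(trimethylsilyl)hept-4-en-6-ynoate, via zinc homoenolate 5 (not isolated)
Conditions: 4, Zn (activated with BrCH2CH2Br and Me3SiCl), THF, 35 °C; then 3, Pd(OAc)2 (2 mol%), SPhos (4 mol%), THF, 23 °C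
Reagents that add atoms: none
Why: Negishi sp3–sp2 coupling of the ester-tolerant alkylzinc with the activated alkenyl chloride retains the Z alkene and forms C4–C5.

Step 3
Reactants: 6 ethyl (Z)-7-(trimethylsilyl)hept-4-en-6-ynoate
Product: 7 (Z)-7-(trimethylsilyl)hept-4-en-6-ynal
Conditions: i-Bu2AlH (1.05 equiv), CH2Cl2, –78 °C; aq. potassium sodium tartrate
Reagents that add atoms: none
Why: Low-temperature partial ester reduction stops at the tetrahedral aluminium hemiacetal, which releases the aldehyde on work-up; the silyl alkyne is inert at –78 °C.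

Step 4
Reactants: 7 (Z)-7-(trimethylsilyl)hept-4-en-6-ynal
Product: 8 (2R,4Z)-2-chloro-7-(trimethylsilyl)hept-4-en-6-ynal
Conditions: (5R)-5-benzyl-2,2,3-trimethylimidazolidin-4-one trifluoroacetate (5 mol%), 2,3,4,5,6,6-hexachlorocyclohexa-2,4-dien-1-one (1.2 equiv), acetone, –30 °C; used crude
Reagents that add atoms: 2,3,4,5,6,6-hexachlorocyclohexa-2,4-dien-1-one, O=C1C(Cl)=C(Cl)C(Cl)=C(Cl)C1(Cl)Cl
Why: Enamine-catalysed enantioselective α-chlorination sets C6; the (5R) catalyst is chosen as the mirror image of the one I recall giving (S)-2-chloroalkanals, and the sense must be confirmed on the derived chlorohydrin.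

Step 5
Reactants: 8 (2R,4Z)-2-chloro-7-(trimethylsilyl)hept-4-en-6-ynal; 9 1,1-dimethoxypropan-2-one
Product: 10 (4S,5R,7Z)-5-chloro-4-hydroxy-1,1-dimethoxy-10-(trimethylsilyl)dec-7-en-9-yn-2-one
Conditions: 9, LiN(i-Pr)2 (1.1 equiv), THF, –78 °C; then 8, –78 °C, 30 min; aq. NH4Cl at –78 °C
Reagents that add atoms: none
Why: Lithium aldol addition of the kinetic methyl-ketone enolate to the α-chloroaldehyde follows the Cornforth model and gives the 1,2-anti chlorohydrin, setting C7 (S) relative to C6 (R) while forming C7–C8.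

Step 6
Reactants: 10 (4S,5R,7Z)-5-chloro-4-hydroxy-1,1-dimethoxy-10-(trimethylsilyl)dec-7-en-9-yn-2-one
Product: 12 (3S,5S)-5-[(1R,3Z)-1-chloro-6-(trimethylsilyl)hex-3-en-5-yn-1-yl]-2-methoxyoxolan-3-ol (anomeric mixture), via anti-diol 11 (not isolated)
Conditions: Me4NBH(OAc)3 (5 equiv), MeCN/AcOH 1:1, –30 °C; then MeOH, camphorsulfonic acid (excess over acetate), 23 °C
Reagents that add atoms: none
Why: Evans–Saksena reduction delivers hydride intramolecularly from the C7-bound acetoxyborohydride through a chair transition state to give the 1,3-anti diol (C9 S), and acid-catalysed transacetalisation of the C7 hydroxyl onto the C10 acetal then closes the oxolane without base, so the chlorohydrin cannot form an epoxide.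

Step 7
Reactants: 12 (3S,5S)-5-[(1R,3Z)-1-chloro-6-(trimethylsilyl)hex-3-en-5-yn-1-yl]-2-methoxyoxolan-3-ol
Product: 13 (3S,5S)-5-[(1R,3Z)-1-chloro-6-(trimethylsilyl)hex-3-en-5-yn-1-yl]-2-methoxyoxolan-3-yl benzoate (anomeric mixture)
Conditions: BzCl, pyridine, DMAP (cat.), CH2Cl2, 0 to 23 °C
Reagents that add atoms: benzoyl chloride, O=C(Cl)c1ccccc1
Why: Standard acylation of the only free hydroxyl installs a participating C9 ester that later directs 1,2-trans substitution at C10.

Step 8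
Reactants: 2 ethynyltrimethylsilane; 14 propanoyl chloride
Product: 15 1-(trimethylsilyl)pent-1-yn-3-one
Conditions: PdCl2(PPh3)2 (1 mol%), CuI (2 mol%), Et3N (1.2 equiv), THF, 23 °C
Reagents that add atoms: none
Why: Acyl Sonogashira coupling of the terminal alkyne with the acid chloride gives the ynone directly without over-addition.

Step 9
Reactants: 15 1-(trimethylsilyl)pent-1-yn-3-one
Product: 16 (S)-1-(trimethylsilyl)pent-1-yn-3-ol
Conditions: Ru[(S,S)-TsDPEN](p-cymene) (0.5 mol%), i-PrOH, 23 °C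
Reagents that add atoms: none
Why: Noyori asymmetric transfer hydrogenation of the alkynyl ketone sets C13 as the (S)-carbinol, the alkynyl group taking the role of the π-substituent in the metal–ligand bifunctional transition state.

Step 10
Reactants: 16 (S)-1-(trimethylsilyl)pent-1-yn-3-ol
Product: 17 (S)-tert-butyldimethyl{[1-(trimethylsilyl)pent-1-yn-3-yl]oxy}silane
Conditions: t-BuMe2SiCl, imidazole, DMF, 23 °C
Reagents that add atoms: tert-butyl(chloro)dimethylsilane, CC(C)(C)[Si](C)(C)Cl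
Why: Standard silylation protects the C13 carbinol with a group that survives carbonate methanolysis and the later ring bromination.

Step 11
Reactants: 17 (S)-tert-butyldimethyl{[1-(trimethylsilyl)pent-1-yn-3-yl]oxy}silane
Product: 18 (S)-tert-butyl(pent-1-yn-3-yloxy)dimethylsilane
Conditions: K2CO3 (0.2 equiv), MeOH, 23 °C
Reagents that add atoms: none
Why: Base-catalysed methanolysis cleaves only the C(sp)–Si bond, leaving the silyl ether intact.

Step 12
Reactants: 18 (S)-tert-butyl(pent-1-yn-3-yloxy)dimethylsilane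
Product: 19 (S)-tert-butyl[(1-iodopent-1-yn-3-yl)oxy]dimethylsilane
Conditions: N-iodosuccinimide (1.1 equiv), AgNO3 (10 mol%), acetone, 23 °C
Reagents that add atoms: N-iodosuccinimide, O=C1CCC(=O)N1I
Why: Silver-acetylide-mediated electrophilic iodination of the terminal alkyne is fast and leaves the stereocentre untouched.

Step 13
Reactants: 19 (S)-tert-butyl[(1-iodopent-1-yn-3-yl)oxy]dimethylsilane
Product: 20 (S,Z)-tert-butyl[(1-iodopent-1-en-3-yl)oxy]dimethylsilane
Conditions: 2-nitrobenzenesulfonohydrazide (2 equiv), Et3N, THF/i-PrOH, 23 °C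
Reagents that add atoms: none
Why: Diimide generated in the flask adds H2 suprafacially to the iodoalkyne (cis reduction), giving the Z-alkenyl iodide that later becomes the C11=C12 alkene.

Step 14
Reactants: 13 (3S,5S)-5-[(1R,3Z)-1-chloro-6-(trimethylsilyl)hex-3-en-5-yn-1-yl]-2-methoxyoxolan-3-yl benzoate; 20 (S,Z)-tert-butyl[(1-iodopent-1-en-3-yl)oxy]dimethylsilane
Product: 24 (2R,3S,5S)-2-[(1Z,3S)-3-(tert-butyldimethylsilyloxy)pent-1-en-1-yl]-5-[(1R,3Z)-1-chloro-6-(trimethylsilyl)hex-3-en-5-yn-1-yl]oxolan-3-yl benzoate, via furanosyl bromide 21 (not isolated), via alkenyllithium 22 (not isolated), via alkenylzinc chloride 23 (not isolated)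
Conditions: 13, Me3SiBr (2 equiv), CH2Cl2, 0 to 23 °C, then evaporate; separately 20, t-BuLi (2.0 equiv), Et2O, –78 °C, then ZnCl2 (1.1 equiv, THF), –78 to 0 °C; combine (1.5 equiv zinc reagent), NiCl2(dme) (10 mol%), 4,4',4''-tri-tert-butyl-2,2':6',2''-terpyridine (12 mol%), DMA/THF, 0 to 23 °C
Reagents that add atoms: none
Why: Proposed new method: a nickel-catalysed, stereoconvergent Negishi alkenylation of a 3-deoxyfuranosyl bromide with a configurationally defined (Z)-alkenylzinc, in which a monovalent nickel–alkenyl species abstracts bromine from C10 to give an α-oxy radical that recombines with nickel and reductively eliminates on the face opposite both the C9 benzoate and the C7 side chain (any ionic leakage through the benzoate-bridged acyloxonium ion leads to the same 1,2-trans face), so C10 is set (R) whatever the anomeric composition of 21 and the Z geometry is retained; the closest known reaction types are the nickel-catalysed Negishi coupling of pyranosyl halides with alkyl- and arylzinc reagents and the nickel-catalysed decarboxylative alkenylation of α-oxy redox-active esters with alkenylzincs.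

Step 15
Reactants: 24 (2R,3S,5S)-2-[(1Z,3S)-3-(tert-butyldimethylsilyloxy)pent-1-en-1-yl]-5-[(1R,3Z)-1-chloro-6-(trimethylsilyl)hex-3-en-5-yn-1-yl]oxolan-3-yl benzoate
Product: 25 (2R,3S,5S)-2-[(1Z,3S)-3-(tert-butyldimethylsilyloxy)pent-1-en-1-yl]-5-[(1R,3Z)-1-chlorohex-3-en-5-yn-1-yl]oxolan-3-ol
Conditions: K2CO3 (0.3 equiv), MeOH, 23 °C
Reagents that add atoms: none
Why: Carbonate-catalysed methanolysis (transesterification) removes the benzoate and the alkynyl silane in one operation while the secondary silyl ether and both alkyl halide positions are untouched.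

Step 16
Reactants: 25 (2R,3S,5S)-2-[(1Z,3S)-3-(tert-butyldimethylsilyloxy)pent-1-en-1-yl]-5-[(1R,3Z)-1-chlorohex-3-en-5-yn-1-yl]oxolan-3-ol
Product: 26 tert-butyl{[(1Z,3S)-1-[(2R,3R,5S)-3-bromo-5-[(1R,3Z)-1-chlorohex-3-en-5-yn-1-yl]oxolan-2-yl]pent-1-en-3-yl]oxy}dimethylsilane
Conditions: CBr4 (3 equiv), P(n-Oct)3 (3 equiv), 1-methylcyclohexene, toluene, 70 °C
Reagents that add atoms: carbon tetrabromide, BrC(Br)(Br)Br
Why: Appel-type (Hooz) deoxybromination displaces the C9 alkoxyphosphonium by bromide with inversion (S to R), putting Br cis to the C10 alkenyl group, with the alkene scavenging HBr.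

Step 17
Reactants: 26 tert-butyl{[(1Z,3S)-1-[(2R,3R,5S)-3-bromo-5-[(1R,3Z)-1-chlorohex-3-en-5-yn-1-yl]oxolan-2-yl]pent-1-en-3-yl]oxy}dimethylsilane
Product: 27 (1Z,3S)-1-[(2R,3R,5S)-3-bromo-5-[(1R,3Z)-1-chlorohex-3-en-5-yn-1-yl]oxolan-2-yl]pent-1-en-3-ol
Conditions: HF·pyridine, THF/pyridine, 0 to 23 °C
Reagents that add atoms: none
Why: Buffered fluoride desilylation frees the allylic alcohol without the basic conditions that could eliminate the secondary bromide or chloride.

Step 18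
Reactants: 27 (1Z,3S)-1-[(2R,3R,5S)-3-bromo-5-[(1R,3Z)-1-chlorohex-3-en-5-yn-1-yl]oxolan-2-yl]pent-1-en-3-ol
Product: 28 (2R,3R,5S)-3-bromo-2-[(1Z,3R)-3-bromopent-1-en-1-yl]-5-[(1R,3Z)-1-chlorohex-3-en-5-yn-1-yl]oxolane (target)
Conditions: 1-bromo-N,N,2-trimethylprop-1-en-1-amine (1.5 equiv), CH2Cl2, –20 to 0 °C
Reagents that add atoms: 1-bromo-N,N,2-trimethylprop-1-en-1-amine, CC(C)=C(Br)N(C)C
Why: The α-haloenamine (Ghosez-type) converts the alcohol into an alkoxy-iminium ion that bromide displaces by direct SN2 under neutral, cold conditions, giving the (13R)-allylic bromide with inversion and little allylic transposition or Z/E erosion.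

**Compound list**

1 | cis-1,2-dichloroethene | Cl/C=C\Cl | starting material
2 | ethynyltrimethylsilane | C#C[Si](C)(C)C | starting material
3 | (Z)-(4-chlorobut-3-en-1-yn-1-yl)trimethylsilane | C[Si](C)(C)C#C/C=C\Cl | intermediate
4 | ethyl 3-iodopropanoate | CCOC(=O)CCI | starting material
5 | (3-ethoxy-3-oxopropyl)zinc iodide | CCOC(=O)CC[Zn]I | intermediate
6 | ethyl (Z)-7-(trimethylsilyl)hept-4-en-6-ynoate | CCOC(=O)CC/C=C\C#C[Si](C)(C)C | intermediate
7 | (Z)-7-(trimethylsilyl)hept-4-en-6-ynal | O=CCC/C=C\C#C[Si](C)(C)C | intermediate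
8 | (2R,4Z)-2-chloro-7-(trimethylsilyl)hept-4-en-6-ynal | O=C[C@H](Cl)C/C=C\C#C[Si](C)(C)C | intermediate
9 | 1,1-dimethoxypropan-2-one | COC(OC)C(C)=O | starting material
10 | (4S,5R,7Z)-5-chloro-4-hydroxy-1,1-dimethoxy-10-(trimethylsilyl)dec-7-en-9-yn-2-one | COC(OC)C(=O)C[C@H](O)[C@H](Cl)C/C=C\C#C[Si](C)(C)C | intermediate
11 | (2S,4S,5R,7Z)-5-chloro-1,1-dimethoxy-10-(trimethylsilyl)dec-7-en-9-yne-2,4-diol | COC(OC)[C@@H](O)C[C@H](O)[C@H](Cl)C/C=C\C#C[Si](C)(C)C | intermediate
12 | (3S,5S)-5-[(1R,3Z)-1-chloro-6-(trimethylsilyl)hex-3-en-5-yn-1-yl]-2-methoxyoxolan-3-ol (both anomers) | C[Si](C)(C)C#C/C=C\C[C@@H](Cl)[C@@H]1C[C@H](O)C(OC)O1 | intermediate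
13 | (3S,5S)-5-[(1R,3Z)-1-chloro-6-(trimethylsilyl)hex-3-en-5-yn-1-yl]-2-methoxyoxolan-3-yl benzoate (both anomers) | C[Si](C)(C)C#C/C=C\C[C@@H](Cl)[C@@H]1C[C@H](OC(=O)c2ccccc2)C(OC)O1 | intermediate
14 | propanoyl chloride | CCC(=O)Cl | starting material
15 | 1-(trimethylsilyl)pent-1-yn-3-one | CCC(=O)C#C[Si](C)(C)C | intermediate
16 | (S)-1-(trimethylsilyl)pent-1-yn-3-ol | C[Si](C)(C)C#C[C@@H](O)CC | intermediate
17 | (S)-tert-butyldimethyl{[1-(trimethylsilyl)pent-1-yn-3-yl]oxy}silane | C[Si](C)(C)C#C[C@@H](O[Si](C)(C)C(C)(C)C)CC | intermediate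
18 | (S)-tert-butyl(pent-1-yn-3-yloxy)dimethylsilane | C#C[C@@H](O[Si](C)(C)C(C)(C)C)CC | intermediate
19 | (S)-tert-butyl[(1-iodopent-1-yn-3-yl)oxy]dimethylsilane | IC#C[C@@H](O[Si](C)(C)C(C)(C)C)CC | intermediate
20 | (S,Z)-tert-butyl[(1-iodopent-1-en-3-yl)oxy]dimethylsilane | I/C=C\[C@@H](O[Si](C)(C)C(C)(C)C)CC | intermediate
21 | (3S,5S)-2-bromo-5-[(1R,3Z)-1-chloro-6-(trimethylsilyl)hex-3-en-5-yn-1-yl]oxolan-3-yl benzoate (anomeric mixture) | C[Si](C)(C)C#C/C=C\C[C@@H](Cl)[C@@H]1C[C@H](OC(=O)c2ccccc2)C(Br)O1 | intermediate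
22 | [(1Z,3S)-3-(tert-butyldimethylsilyloxy)pent-1-en-1-yl]lithium | [Li]/C=C\[C@@H](O[Si](C)(C)C(C)(C)C)CC | intermediate
23 | [(1Z,3S)-3-(tert-butyldimethylsilyloxy)pent-1-en-1-yl]zinc chloride | Cl[Zn]/C=C\[C@@H](O[Si](C)(C)C(C)(C)C)CC | intermediate
24 | (2R,3S,5S)-2-[(1Z,3S)-3-(tert-butyldimethylsilyloxy)pent-1-en-1-yl]-5-[(1R,3Z)-1-chloro-6-(trimethylsilyl)hex-3-en-5-yn-1-yl]oxolan-3-yl benzoate | C[Si](C)(C)C#C/C=C\C[C@@H](Cl)[C@@H]1C[C@H](OC(=O)c2ccccc2)[C@@H](/C=C\[C@@H](O[Si](C)(C)C(C)(C)C)CC)O1 | intermediate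
25 | (2R,3S,5S)-2-[(1Z,3S)-3-(tert-butyldimethylsilyloxy)pent-1-en-1-yl]-5-[(1R,3Z)-1-chlorohex-3-en-5-yn-1-yl]oxolan-3-ol | C#C/C=C\C[C@@H](Cl)[C@@H]1C[C@H](O)[C@@H](/C=C\[C@@H](O[Si](C)(C)C(C)(C)C)CC)O1 | intermediate
26 | tert-butyl{[(1Z,3S)-1-[(2R,3R,5S)-3-bromo-5-[(1R,3Z)-1-chlorohex-3-en-5-yn-1-yl]oxolan-2-yl]pent-1-en-3-yl]oxy}dimethylsilane | C#C/C=C\C[C@@H](Cl)[C@@H]1C[C@@H](Br)[C@@H](/C=C\[C@@H](O[Si](C)(C)C(C)(C)C)CC)O1 | intermediate
27 | (1Z,3S)-1-[(2R,3R,5S)-3-bromo-5-[(1R,3Z)-1-chlorohex-3-en-5-yn-1-yl]oxolan-2-yl]pent-1-en-3-ol | C#C/C=C\C[C@@H](Cl)[C@@H]1C[C@@H](Br)[C@@H](/C=C\[C@@H](O)CC)O1 | intermediate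
28 | (2R,3R,5S)-3-bromo-2-[(1Z,3R)-3-bromopent-1-en-1-yl]-5-[(1R,3Z)-1-chlorohex-3-en-5-yn-1-yl]oxolane | C#C/C=C\C[C@@H](Cl)[C@@H]1C[C@@H](Br)[C@@H](/C=C\[C@H](Br)CC)O1 | target

**Step count**
- Total steps: 18.
- Longest linear sequence: 12 (steps 1–7, then 14–18). The second branch (steps 8–13) joins at step 14.

**Steps most likely to fail, with fallbacks**

Step 14 (the proposed new coupling). The risks are β-benzoyloxy elimination from the C10–nickel intermediate to a 2,3-dihydrofuran, uncatalysed ionic alkenylation, and partial Z/E erosion. The fallback uses known chemistry, sets out from 13 and 18, and returns at 24. Alkyne 18 is lithiated (n-BuLi, THF, –78 °C) and quenched with Bu3SnCl to give (S)-tert-butyldimethyl{[1-(tributylstannyl)pent-1-yn-3-yl]oxy}silane F1. Lewis-acid C-glycosylation of 13 with F1 (ZnCl2 or SnCl4, CH2Cl2, –20 °C) goes through the benzoate-bridged acyloxonium ion and gives the 1,2-trans alkynyl C-glycoside (2R,3S,5S)-2-[(3S)-3-(tert-butyldimethylsilyloxy)pent-1-yn-1-yl]-5-[(1R,3Z)-1-chloro-6-(trimethylsilyl)hex-3-en-5-yn-1-yl]oxolan-3-yl benzoate F2. Semi-hydrogenation of F2 over Pd/CaCO3 poisoned with Pb(OAc)2 (quinoline, H2, EtOAc), stopped at one equivalent, gives 24. This relies on the dialkyl alkyne being reduced faster than the silyl-capped enyne, which is the weak point of the fallback.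

Step 5 (aldol). The α-chloroaldehyde can epimerise or lose HCl under the basic enolate, and the anti/syn ratio may be modest. The fallback sets out from 9 and 8 and returns at 10. Ketone 9 is converted (Me3SiOTf, Et3N, CH2Cl2, 0 °C) into the enol silane [(3,3-dimethoxyprop-1-en-2-yl)oxy]trimethylsilane F3. F3 is added to 8 in a Mukaiyama aldol (BF3·OEt2, CH2Cl2, –78 °C; aqueous work-up). This is a non-basic, open-transition-state addition that is also expected to be Cornforth-anti.

Step 18 (final allylic bromination). The risks are SN2' transposition to C11, Z/E isomerisation and partial loss of configuration at C13. The fallback sets out from 27 and returns at 28. The alcohol is converted at –40 °C (MsCl, Et3N, CH2Cl2) into the discrete sulfonate (1Z,3S)-1-[(2R,3R,5S)-3-bromo-5-[(1R,3Z)-1-chlorohex-3-en-5-yn-1-yl]oxolan-2-yl]pent-1-en-3-yl methanesulfonate F4. F4 is displaced cold with LiBr (THF, –20 °C) in a separate SN2 step with inversion, which replaces the one-pot iminium activation with a sulfonate displaced by an external bromide salt.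

**Further compounds**

F1 | step 14 | (S)-tert-butyldimethyl{[1-(tributylstannyl)pent-1-yn-3-yl]oxy}silane | CCCC[Sn](CCCC)(CCCC)C#C[C@@H](O[Si](C)(C)C(C)(C)C)CC
F2 | step 14 | (2R,3S,5S)-2-[(3S)-3-(tert-butyldimethylsilyloxy)pent-1-yn-1-yl]-5-[(1R,3Z)-1-chloro-6-(trimethylsilyl)hex-3-en-5-yn-1-yl]oxolan-3-yl benzoate | C[Si](C)(C)C#C/C=C\C[C@@H](Cl)[C@@H]1C[C@H](OC(=O)c2ccccc2)[C@@H](C#C[C@@H](O[Si](C)(C)C(C)(C)C)CC)O1
F3 | step 5 | [(3,3-dimethoxyprop-1-en-2-yl)oxy]trimethylsilane | COC(OC)C(=C)O[Si](C)(C)C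
F4 | step 18 | (1Z,3S)-1-[(2R,3R,5S)-3-bromo-5-[(1R,3Z)-1-chlorohex-3-en-5-yn-1-yl]oxolan-2-yl]pent-1-en-3-yl methanesulfonate | C#C/C=C\C[C@@H](Cl)[C@@H]1C[C@@H](Br)[C@@H](/C=C\[C@@H](OS(C)(=O)=O)CC)O1
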